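Germacranolide numbering is used: carbocycle C1–C10, lactone ring O–C6–C7–C11(=C13)–C12, methyl C14 on C10, methylene C15 on C4. Everything rests on disconnecting C7–C8, which makes the C8 carbinol homoallylic to the C11=C13 methylene of the lactone ring. An intramolecular Nozaki–Hiyama–Kishi allylation of a 3-(bromomethyl)butenolide (C13–Br, C7=C11) onto a C8 aldehyde closes the ten-membered carbocycle, sets C7 and C8 and creates the exocyclic methylene in one operation. The acyclic precursor already carries both epoxides, the C4 methylene and the silylated C5 hydroxyl; it is assembled from a Sharpless-derived epoxy aldehyde and an allyl chloride fragment by asymmetric chloroallylboration.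

Key step: step 14

Remark on the chemistry: Ipc = isopinocampheyl; the two Ipc2BOMe antipodes are assigned on the assumption that the reagent derived from (+)-α-pinene attacks the Si face of an aldehyde and its antipode the Re face.

Step 1
Reactants: 1 4-[(tert-butyldimethylsilyl)oxy]but-1-yne
Product: 3 (2E)-5-[(tert-butyldimethylsilyl)oxy]-3-methylpent-2-en-1-ol, via alkenyl(dimethyl)alane 2 (not isolated)
Conditions: Me3Al, Cp2ZrCl2 (20 mol%), CH2Cl2, 0 °C to rt; then n-BuLi, THF, −78 °C; (CH2O)n, −78 °C to rt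
Reagents that add atoms: trimethylaluminium C[Al](C)C; paraformaldehyde (formaldehyde unit) C=O
Why: Negishi zirconium-catalysed syn-carboalumination places methyl (C14) and aluminium cis on the alkyne, and hydroxymethylation of the derived alanate proceeds with retention, so only the E-trisubstituted allylic alcohol should form.

Step 2
Reactants: 3 (2E)-5-[(tert-butyldimethylsilyl)oxy]-3-methylpent-2-en-1-ol
Product: 4 [(2R,3R)-3-{2-[(tert-butyldimethylsilyl)oxy]ethyl}-3-methyloxiran-2-yl]methanol
Conditions: Ti(OiPr)4 (10 mol%), D-(−)-diethyl tartrate (12 mol%), t-BuOOH, 4 Å molecular sieves, CH2Cl2, −20 °C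
Reagents that add atoms: tert-butyl hydroperoxide CC(C)(C)OO
Why: Sharpless asymmetric epoxidation of a geraniol-type E-allylic alcohol; the D-(−)-tartrate ligand directs oxygen to the face that gives the (2R,3R)-epoxy alcohol, setting C1 and C10.

Step 3
Reactants: 4 [(2R,3R)-3-{2-[(tert-butyldimethylsilyl)oxy]ethyl}-3-methyloxiran-2-yl]methanol
Product: 5 (2S,3R)-3-{2-[(tert-butyldimethylsilyl)oxy]ethyl}-3-methyloxirane-2-carbaldehyde
Conditions: Dess–Martin periodinane, NaHCO3, CH2Cl2, 0 °C to rt
Reagents that add atoms: none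
Why: Dess–Martin oxidation of the primary epoxy alcohol stops at the aldehyde and should neither open nor epimerise the epoxide.

Step 4
Reactants: 6 4-methoxybenzyl alcohol; 7 allyl bromide
Product: 8 allyl 4-methoxybenzyl ether
Conditions: NaH, THF/DMF, 0 °C; then 7, rt
Reagents that add atoms: none
Why: Williamson ether synthesis, alkoxide SN2 displacement on allyl bromide.

Step 5
Reactants: 8 allyl 4-methoxybenzyl ether; 9 methacrolein
Product: 11 (3S,4S)-4-[(4-methoxybenzyl)oxy]-2-methylhexa-1,5-dien-3-ol, via alkoxyallylborane 10 (not isolated)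
Conditions: 8, s-BuLi, THF, −78 °C; (+)-Ipc2BOMe [from (−)-α-pinene]; BF3·OEt2; 9, −78 °C; then NaOH, H2O2, 0 °C to rt
Reagents that add atoms: none
Why: Brown γ-alkoxyallylboration; the borane with the alkoxy group cis to CH2B adds through a chair transition state to the Re face of methacrolein under Ipc control, giving the syn-diol monoether and setting C5 and C6.

Step 6
Reactants: 11 (3S,4S)-4-[(4-methoxybenzyl)oxy]-2-methylhexa-1,5-dien-3-ol
Product: 12 tert-butyl({(3S,4S)-4-[(4-methoxybenzyl)oxy]-2-methylhexa-1,5-dien-3-yl}oxy)dimethylsilane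
Conditions: TBSOTf, 2,6-lutidine, CH2Cl2, −78 to 0 °C
Reagents that add atoms: tert-butyldimethylsilyl triflate CC(C)(C)[Si](C)(C)OS(=O)(=O)C(F)(F)F
Why: Standard silyl ether formation on the hindered secondary allylic alcohol with a silyl triflate and a non-nucleophilic base; it protects the C5 hydroxyl until the last step.

Step 7
Reactants: 12 tert-butyl({(3S,4S)-4-[(4-methoxybenzyl)oxy]-2-methylhexa-1,5-dien-3-yl}oxy)dimethylsilane
Product: 13 tert-butyl({(3S,4S)-2-(chloromethyl)-4-[(4-methoxybenzyl)oxy]hexa-1,5-dien-3-yl}oxy)dimethylsilane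
Conditions: N-chlorosuccinimide, PhSeCl (10 mol%), CH2Cl2, rt
Reagents that add atoms: N-chlorosuccinimide ClN1C(=O)CCC1=O
Why: Selenium-catalysed ene-type allylic chlorination is specific for the electron-rich 1,1-disubstituted alkene and transposes it toward the methyl group (elimination away from the silyloxy carbon), so the vinyl group and the anisyl ring should stay intact.

Step 8
Reactants: 13 tert-butyl({(3S,4S)-2-(chloromethyl)-4-[(4-methoxybenzyl)oxy]hexa-1,5-dien-3-yl}oxy)dimethylsilane; 5 (2S,3R)-3-{2-[(tert-butyldimethylsilyl)oxy]ethyl}-3-methyloxirane-2-carbaldehyde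
Product: 16 acyclic bis-epoxide with C8–OTBS; 1,10-epoxide; cis-2,3-epoxide; C4 methylene; C5–OTBS; C6–OPMB; C7 vinyl (C10 R; C1 R; C2 S; C3 S; C5 S; C6 S), via chloroallylborane 14 (not isolated), via syn-chlorohydrin 15 (not isolated)
Conditions: 13 (1.5 equiv), (−)-Ipc2BOMe [from (+)-α-pinene], LiN(c-C6H11)2, Et2O/THF, −95 °C; BF3·OEt2; 5, −95 °C; then 3 M NaOH, 30% H2O2, 0 °C to rt
Reagents that add atoms: none
Why: Brown-type γ-chloroallylboration; the borane with chlorine cis to CH2B adds through a chair transition state to the Si face of 5 under Ipc control to give the syn-chlorohydrin (C2 and C3 set, C4=C15 formed by allyl transposition), and the basic work-up closes it with inversion at C3 to the cis-epoxide.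

Step 9
Reactants: 16 acyclic bis-epoxide (C6–OPMB)
Product: 17 C6 alcohol of 16 (C10 R; C1 R; C2 S; C3 S; C5 S; C6 S)
Conditions: DDQ, CH2Cl2/pH 7 buffer, 0 °C
Reagents that add atoms: none
Why: Oxidative cleavage of the 4-methoxybenzyl ether by DDQ (oxocarbenium formation and hydrolysis) is neutral and should leave epoxides, silyl ethers and the isolated alkenes untouched.

Step 10
Reactants: 17 C6 alcohol; 18 2-(bromomethyl)acrylic acid
Product: 19 C6 2-(bromomethyl)acrylate ester of 17
Conditions: 18, N,N'-diisopropylcarbodiimide, DMAP (10 mol%), CH2Cl2, 0 °C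
Reagents that add atoms: none
Why: Steglich esterification; with only catalytic DMAP at 0 °C, acylation of the C6 hydroxyl should outrun displacement of the allylic bromide, and no alkoxide is formed that could trigger silyl migration.

Step 11
Reactants: 19 C6 2-(bromomethyl)acrylate ester
Product: 20 3-(bromomethyl)butenolide (lactone O–C6–C7=C11–C12; C13–Br; C8–OTBS; C5–OTBS; both epoxides; C4 methylene)
Conditions: second-generation Hoveyda–Grubbs catalyst (10 mol%), toluene, 70 °C
Reagents that add atoms: none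
Why: Ring-closing metathesis; the carbene loads on the only monosubstituted alkene (C7 vinyl) and closes the five-membered butenolide onto the acrylate, while the C4 methylene would require a tetrasubstituted alkene and alkyl bromides and epoxides are tolerated by ruthenium carbenes.

Step 12
Reactants: 20 3-(bromomethyl)butenolide (C8–OTBS)
Product: 21 primary C8 alcohol of 20
Conditions: Et3N·3HF, MeCN, rt
Reagents that add atoms: none
Why: Fluoride desilylation with the weakly acidic, amine-free Et3N·3HF should cleave the unhindered primary silyl ether much faster than the hindered secondary one, without opening epoxides or displacing the allylic bromide.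

Step 13
Reactants: 21 primary C8 alcohol
Product: 22 C8 aldehyde (β,γ-epoxy aldehyde carrying the 3-(bromomethyl)butenolide)
Conditions: Dess–Martin periodinane, NaHCO3, CH2Cl2, 0 °C; used crude at once
Reagents that add atoms: none
Why: Buffered Dess–Martin oxidation is neutral enough to give the β,γ-epoxy aldehyde without β-elimination or reaction at the allylic bromide.

Step 14
Reactants: 22 C8 aldehyde
Product: 24 ten-membered 8-hydroxy-11(13)-methylene lactone with C5–OTBS (C1 R; C2 S; C3 S; C5 S; C6 S; C7 R; C8 S; C10 R), via allylchromium species 23 (not isolated)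
Conditions: CrCl2 (10 equiv), THF, rt, syringe-pump addition of 22 (final 2 mM)
Reagents that add atoms: none
Why: Two equivalents of divalent chromium reduce the allylic C13–Br bond of 22 to a nucleophilic allylchromium species of trivalent chromium (23), which adds through its γ-carbon C7 to the C8 aldehyde in a six-membered chair transition state (SE2'), shifting the double bond to C11=C13. The closest known reaction is the Nozaki–Hiyama–Kishi (Barbier) allylation of aldehydes with 2-(bromomethyl)acrylates and 3-(bromomethyl)butenolides, which is also used for medium-ring carbocyclisation. The ten-membered carbocycle closes in the 10-exo-trig mode with respect to the carbonyl group. C7 is controlled by C6, the aldehyde being delivered to the butenolide face anti to the C5 side chain (trans lactone fusion); C8 is controlled by the chair, in which C9 is equatorial and C6 is fixed trans to C13 across C7=C11, so the C7/C8 relationship should be anti as in the target. The step needs chemoselective reduction of the allylic bromide beside two epoxides and the aldehyde, γ- over α-attack and cyclisation over oligomerisation; the much faster reduction of allylic bromides by CrCl2, the closed transition state and slow addition at high dilution should secure these. The β,γ-epoxy aldehyde meets only this nearly neutral medium and is consumed as it is added.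

Step 15
Reactants: 24 ten-membered 8-hydroxy lactone; 25 methacrylic anhydride
Product: 26 8-O-methacrylate of 24 (C5–OTBS)
Conditions: 25, Et3N, DMAP (cat.), CH2Cl2, 0 °C to rt
Reagents that add atoms: none
Why: DMAP-catalysed acylation of the only free hydroxyl (C8) by the anhydride.

Step 16
Reactants: 26 8-O-methacrylate (C5–OTBS)
Product: 27 target EANPDB:COMP_00178
Conditions: HF·pyridine, pyridine, THF, 0 °C to rt
Reagents that add atoms: none
Why: Buffered HF·pyridine should remove the secondary silyl ether without opening the epoxides or adding to the two acrylate-type acceptors, releasing the C5 hydroxyl.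

Compound list
1 | 4-[(tert-butyldimethylsilyl)oxy]but-1-yne | C#CCCO[Si](C)(C)C(C)(C)C | starting material
2 | dimethyl[(1E)-2-methyl-4-(tert-butyldimethylsilyloxy)but-1-en-1-yl]alane | C[Al](C)/C=C(C)/CCO[Si](C)(C)C(C)(C)C | intermediate (not isolated)
3 | (2E)-5-[(tert-butyldimethylsilyl)oxy]-3-methylpent-2-en-1-ol | OC/C=C(C)/CCO[Si](C)(C)C(C)(C)C | intermediate
4 | [(2R,3R)-3-{2-[(tert-butyldimethylsilyl)oxy]ethyl}-3-methyloxiran-2-yl]methanol | CC(C)(C)[Si](C)(C)OCC[C@@]1(C)O[C@@H]1CO | intermediate
5 | (2S,3R)-3-{2-[(tert-butyldimethylsilyl)oxy]ethyl}-3-methyloxirane-2-carbaldehyde | CC(C)(C)[Si](C)(C)OCC[C@@]1(C)O[C@@H]1C=O | intermediate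
6 | 4-methoxybenzyl alcohol | COc1ccc(CO)cc1 | starting material
7 | allyl bromide | C=CCBr | starting material
8 | allyl 4-methoxybenzyl ether | C=CCOCc1ccc(OC)cc1 | intermediate
9 | methacrolein | C=C(C)C=O | starting material
10 | [(2Z)-3-(4-methoxybenzyloxy)prop-2-en-1-yl]bis(isopinocampheyl)borane, Ipc from (−)-α-pinene | COc1ccc(CO/C=C\CB([C@H]2C[C@H]3C[C@@H]([C@@H]2C)C3(C)C)[C@H]2C[C@H]3C[C@@H]([C@@H]2C)C3(C)C)cc1 | intermediate (not isolated)
11 | (3S,4S)-4-[(4-methoxybenzyl)oxy]-2-methylhexa-1,5-dien-3-ol | C=C(C)[C@H](O)[C@@H](OCc1ccc(OC)cc1)C=C | intermediate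
12 | tert-butyl({(3S,4S)-4-[(4-methoxybenzyl)oxy]-2-methylhexa-1,5-dien-3-yl}oxy)dimethylsilane | C=C(C)[C@H](O[Si](C)(C)C(C)(C)C)[C@@H](OCc1ccc(OC)cc1)C=C | intermediate
13 | tert-butyl({(3S,4S)-2-(chloromethyl)-4-[(4-methoxybenzyl)oxy]hexa-1,5-dien-3-yl}oxy)dimethylsilane | ClCC(=C)[C@H](O[Si](C)(C)C(C)(C)C)[C@@H](OCc1ccc(OC)cc1)C=C | intermediate
14 | γ-chloroallyl-bis(isopinocampheyl)borane from 13 (Cl cis to CH2B; Ipc from (+)-α-pinene) | Cl/C=C(\CB([C@@H]1C[C@@H]2C[C@H]([C@H]1C)C2(C)C)[C@@H]1C[C@@H]2C[C@H]([C@H]1C)C2(C)C)[C@H](O[Si](C)(C)C(C)(C)C)[C@@H](OCc1ccc(OC)cc1)C=C | intermediate (not isolated)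
15 | syn-chlorohydrin (C2–OH, C3–Cl; C10 R, C1 R, C2 R, C3 R, C5 S, C6 S) | CC(C)(C)[Si](C)(C)OCC[C@@]1(C)O[C@@H]1[C@@H](O)[C@H](Cl)C(=C)[C@H](O[Si](C)(C)C(C)(C)C)[C@@H](OCc1ccc(OC)cc1)C=C | intermediate (not isolated)
16 | acyclic bis-epoxide, C8–OTBS, C5–OTBS, C6–OPMB, C7 vinyl | CC(C)(C)[Si](C)(C)OCC[C@@]1(C)O[C@@H]1[C@H]1O[C@H]1C(=C)[C@H](O[Si](C)(C)C(C)(C)C)[C@@H](OCc1ccc(OC)cc1)C=C | intermediate
17 | C6 alcohol of 16 | CC(C)(C)[Si](C)(C)OCC[C@@]1(C)O[C@@H]1[C@H]1O[C@H]1C(=C)[C@H](O[Si](C)(C)C(C)(C)C)[C@@H](O)C=C | intermediate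
18 | 2-(bromomethyl)acrylic acid | C=C(CBr)C(=O)O | starting material
19 | C6 2-(bromomethyl)acrylate of 17 | CC(C)(C)[Si](C)(C)OCC[C@@]1(C)O[C@@H]1[C@H]1O[C@H]1C(=C)[C@H](O[Si](C)(C)C(C)(C)C)[C@@H](OC(=O)C(=C)CBr)C=C | intermediate
20 | 3-(bromomethyl)butenolide, C8–OTBS | CC(C)(C)[Si](C)(C)OCC[C@@]1(C)O[C@@H]1[C@H]1O[C@H]1C(=C)[C@H](O[Si](C)(C)C(C)(C)C)[C@H]1OC(=O)C(CBr)=C1 | intermediate
21 | primary C8 alcohol | OCC[C@@]1(C)O[C@@H]1[C@H]1O[C@H]1C(=C)[C@H](O[Si](C)(C)C(C)(C)C)[C@H]1OC(=O)C(CBr)=C1 | intermediate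
22 | C8 aldehyde | O=CC[C@@]1(C)O[C@@H]1[C@H]1O[C@H]1C(=C)[C@H](O[Si](C)(C)C(C)(C)C)[C@H]1OC(=O)C(CBr)=C1 | intermediate
23 | allylchromium dichloride species at C13 (trivalent chromium, solvent ligands omitted) | O=CC[C@@]1(C)O[C@@H]1[C@H]1O[C@H]1C(=C)[C@H](O[Si](C)(C)C(C)(C)C)[C@H]1OC(=O)C(C[Cr](Cl)Cl)=C1 | intermediate (not isolated)
24 | ten-membered 8-hydroxy-11(13)-methylene lactone, C5–OTBS | O[C@H]1C[C@@]2(C)O[C@@H]2[C@H]2O[C@H]2C(=C)[C@H](O[Si](C)(C)C(C)(C)C)[C@H]2OC(=O)C(=C)[C@@H]21 | intermediate
25 | methacrylic anhydride | C=C(C)C(=O)OC(=O)C(C)=C | starting material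
26 | 8-O-methacrylate, C5–OTBS | C=C(C)C(=O)O[C@H]1C[C@@]2(C)O[C@@H]2[C@H]2O[C@H]2C(=C)[C@H](O[Si](C)(C)C(C)(C)C)[C@H]2OC(=O)C(=C)[C@@H]21 | intermediate
27 | EANPDB:COMP_00178 (1R,2S,3S,5S,6S,7R,8S,10R in the numbering above) | C=C(C)C(=O)O[C@H]1C[C@@]2(C)O[C@@H]2[C@H]2O[C@H]2C(=C)[C@H](O)[C@H]2OC(=O)C(=C)[C@@H]21 | target

Total step count: 16. Longest linear sequence: 13 steps (steps 4–16, from 4-methoxybenzyl alcohol); the other branch (steps 1–3, then 8–16) is 12 steps.

Steps most likely to fail

1. Step 8. Deprotonation of the hindered chloride 13 may be slow or unselective, and the required Si-face attack runs against the intrinsic anti preference of the α,β-epoxy aldehyde (mismatched double induction), which could erode the C2 configuration or the syn/cis relationship. The fallback sets out from 5 and returns at 16. Stork–Zhao olefination of 5 (Ph3P+CH2I I−, NaHMDS, THF/HMPA, −78 °C) would give the (Z)-vinyl iodide F1. In parallel, 2-bromoacrolein would be subjected to the alkoxyallylboration of step 5 to give the bromo dienol F2, which is silylated (TBSOTf, 2,6-lutidine) to the bromo diene silyl ether F3. F3 is converted to its alkenylzinc (t-BuLi, −78 °C; ZnCl2) and joined to F1 by Negishi coupling (Pd(PPh3)4, THF, rt) to give the Z-diene F4. The cis-disubstituted alkene of F4 is then epoxidised under reagent control with the dioxirane of the oxazolidinone-bearing glucose-derived Shi ketone (Oxone, K2CO3 buffer, DME/H2O, 0 °C; the catalyst antipode that delivers the 2S,3S-epoxide) to give 16.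

2. Step 14. A tether-distorted or boat-like transition state may give poor facial selectivity at the aldehyde carbon (C8 epimer); β-elimination of the β,γ-epoxy aldehyde and oligomerisation are further losses. The fallback sets out from 22 and returns at 26. If the closure delivers mainly the 8-epimeric alcohol F5, it is carried on by Mitsunobu esterification with methacrylic acid (PPh3, DIAD, toluene, 0 °C), which inverts C8 and gives 26 directly, replacing step 15.

3. Step 7. The electrophilic chlorination may lose chemoselectivity (attack on the vinyl group or the anisyl ring) or transpose the alkene toward C5. The fallback sets out from 12 and returns at 13. Allylic hydroxylation of the isopropenyl methyl (SeO2 cat., t-BuOOH, CH2Cl2) would give the allylic alcohol F6, which is converted to 13 by mesylation and chloride displacement (MsCl, Et3N; LiCl, DMF).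

Further compounds
F1 | step 8 | (Z)-vinyl iodide from 5: tert-butyl(2-{3-[(Z)-2-iodoethenyl]-2-methyloxiran-2-yl}ethoxy)dimethylsilane, epoxide configuration as in 5 | CC(C)(C)[Si](C)(C)OCC[C@@]1(C)O[C@@H]1/C=C\I
F2 | step 8 | (3R,4S)-2-bromo-4-[(4-methoxybenzyl)oxy]hexa-1,5-dien-3-ol | C=C(Br)[C@H](O)[C@@H](OCc1ccc(OC)cc1)C=C
F3 | step 8 | tert-butyldimethylsilyl ether of F2 | C=C(Br)[C@H](O[Si](C)(C)C(C)(C)C)[C@@H](OCc1ccc(OC)cc1)C=C
F4 | step 8 | Z-diene (C2=C3 cis, C4 methylene) with 1,10-epoxide, C5–OTBS, C6–OPMB | CC(C)(C)[Si](C)(C)OCC[C@@]1(C)O[C@@H]1/C=C\C(=C)[C@H](O[Si](C)(C)C(C)(C)C)[C@@H](OCc1ccc(OC)cc1)C=C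
F5 | step 14 | 8-epimer of 24 | O[C@@H]1C[C@@]2(C)O[C@@H]2[C@H]2O[C@H]2C(=C)[C@H](O[Si](C)(C)C(C)(C)C)[C@H]2OC(=O)C(=C)[C@@H]21
F6 | step 7 | (3S,4S)-3-[(tert-butyldimethylsilyl)oxy]-4-[(4-methoxybenzyl)oxy]-2-methylidenehex-5-en-1-ol | OCC(=C)[C@H](O[Si](C)(C)C(C)(C)C)[C@@H](OCc1ccc(OC)cc1)C=C
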